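**Retrosynthetic overview**

- The target comes from one hydride reduction of a lactone–amide. A cis-fused γ-lactone (C1–O to the side-chain CH2OH carbon) fixes the C-1/C-2 cis relation and the Z alkene, an N-methoxy-N-methyl enamide masks the enal, and the triene is made by a stereoretentive Stille coupling with a dienylstannane from 6-methylhept-5-en-2-one.
- The lactone and enamide come from a spiro[4.5]decane hydroxy ketone by C-2 alkylation, hydroxyl-directed reduction and olefination at C-7.
- Key disconnection: the spiro hydroxy ketone comes from a 7-cyclobutylidene-8-methylcyclohexan-8-ol by hydroxyl-directed epoxidation and 1,2-shift of a cyclobutane bond (four-membered ring to five-membered ring). The enabling feature is the tetrasubstituted exocyclic alkene C7=C1′ that joins the six-membered ring to the cyclobutane and is allylic to the tertiary C8–OH: the hydroxyl steers the oxygen, and the strained ring on a tertiary carbon drives the shift that creates the spiro quaternary carbon.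
- The alkylidenecyclobutane comes from 1,4-dioxaspiro[4.5]dec-6-en-8-one, a 3-silyloxypropyl Grignard reagent and cyclobutanone (asymmetric conjugate addition–aldol, dehydration, methyl addition). The one catalyst-set stereocentre (chain carbon) is relayed to the other four.
- Ring order: six-membered ring bought, cyclobutane bought and attached, five-membered ring by ring expansion, temporary lactone last.

Key step: step 4

**Remarks**

- Locants: compounds 5–9 use 1,4-dioxaspiro[4.5]decane numbering (C-6 chain carbon, C-7, C-8). From 10 on, the carbocyclic spiro[4.5]decane is numbered C-1 (five-ring carbonyl or carbinol carbon), C-2 to C-4, C-5 (spiro), C-6 (chain carbon), C-7 (ketal, ketone or alkylidene carbon), C-8, C-9, C-10 (methyl carbinol).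
- Assumption: in step 1 the ligand antipode is the one whose copper complex delivers the alkyl group to the enone face that gives (6S)-6; both antipodes are available.
- Assumption: bromide 1 and phosphonate 18 are taken as commercially available.

**Route**

Step 1
Reactants: 1 (3-bromopropoxy)triisopropylsilane; 2 1,4-dioxaspiro[4.5]dec-6-en-8-one; 3 cyclobutanone
Product: 6 (6S,7R)-7-(1-hydroxycyclobutyl)-6-[3-(triisopropylsilyloxy)propyl]-1,4-dioxaspiro[4.5]decan-8-one, via Grignard reagent 4 (not isolated), via magnesium enolate 5 (not isolated)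
Conditions: Mg, Et2O, 35 °C (1 to 4); CuBr·SMe2 (5 mol %), JosiPhos-type ferrocenyl diphosphine (6 mol %), t-BuOMe, −75 °C, then 2; then 3, −75 to −40 °C; aq. NH4Cl
Reagents that add atoms: none
Why: Copper-catalysed asymmetric conjugate addition of the Grignard reagent sets C-6 under ligand control, and the magnesium enolate formed is trapped at C-7 by the strained ketone 3 (tandem conjugate addition–aldol); the C-7 centre is erased in step 2.

Step 2
Reactants: 6
Product: 7 (6S)-7-cyclobutylidene-6-[3-(triisopropylsilyloxy)propyl]-1,4-dioxaspiro[4.5]decan-8-one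
Conditions: SOCl2, pyridine, CH2Cl2, −20 to 0 °C
Reagents that add atoms: none
Why: Dehydration of the tertiary β-hydroxy ketone through its chlorosulfite (E1cB-type β-elimination) should give the exocyclic tetrasubstituted enone because only H-7 is acidic; C-6 is not touched.

Step 3
Reactants: 7
Product: 8 (6S,8S)-7-cyclobutylidene-8-methyl-6-[3-(triisopropylsilyloxy)propyl]-1,4-dioxaspiro[4.5]decan-8-ol
Conditions: MeLi, CeCl3, THF, −78 °C; aq. NH4Cl
Reagents that add atoms: methyllithium, [Li]C
Why: 1,2-addition of the organocerium reagent to the hindered enone; allylic 1,3-strain against the cyclobutylidene holds the C-6 chain axial, so methyl should enter C-8 from the opposite (equatorial) side and leave the new hydroxyl cis to the chain (axial attack on the chain-equatorial conformer leads to the same isomer).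

Step 4
Reactants: 8
Product: 10 (5R,6S,10S)-10-hydroxy-10-methyl-6-[3-(triisopropylsilyloxy)propyl]spiro[4.5]decane-1,7-dione 7-ethylene ketal, via spiro-epoxide 9 (not isolated)
Conditions: VO(acac)2 (5 mol %), t-BuOOH (1.1 equiv), CH2Cl2, 0 °C; then BF3·OEt2 (20 mol %), −78 to −40 °C
Reagents that add atoms: tert-butyl hydroperoxide, CC(C)(C)OO
Why: The vanadium alkoxide of the tertiary allylic C-8 hydroxyl delivers the peroxide oxygen to the same face of the tetrasubstituted C7=C1′ alkene and gives oxaspiro[2.3]hexane 9; BF3 then breaks the C7–O bond at the tertiary carbon while a cyclobutane C–C bond migrates from the oxygen-bearing C-1′ to C-7 on the face opposite the leaving oxygen. The closest known reaction type is the Lewis-acid rearrangement of epoxides of alkylidenecyclobutanes to cyclopentanones (a Meinwald-type semipinacol ring expansion). The five-membered ring is not closed by a cyclisation but arises by a 1,2-alkyl shift that enlarges the existing four-membered ring by one carbon, driven by relief of cyclobutane strain and formation of the carbonyl group. The new spiro quaternary stereocentre C-5 is controlled by the methyl carbinol (C-8 of 8, C-10 of 10): syn epoxidation followed by migration with inversion places the carbonyl carbon cis to the tertiary hydroxyl, and a detour through hydroxyl capture of the cation and reopening would converge on the same isomer. The step needs face selectivity in the oxygen transfer, secured by the allylic hydroxyl, and migration of the cyclobutane bond in preference to a methyl or ring-carbon shift from the carbinol carbon, secured by ring strain and by the boron-bound alkoxide on C-1′ being the better electron donor.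

Step 5
Reactants: 10
Product: 11 (5R,6S,10S)-10-methyl-6-[3-(triisopropylsilyloxy)propyl]-1,10-bis(trimethylsilyloxy)spiro[4.5]dec-1-en-7-one ethylene ketal
Conditions: Me3SiOTf, Et3N, CH2Cl2, −78 to 0 °C
Reagents that add atoms: trimethylsilyl trifluoromethanesulfonate, C[Si](C)(C)OS(=O)(=O)C(F)(F)F
Why: Soft enolisation and O-silylation: C-2 is the only enolisable position of the C-1 ketone, and capping the tertiary hydroxyl prevents retro-aldol opening of the β-hydroxy ketone under the basic conditions of step 6; no stereocentre is formed.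

Step 6
Reactants: 11
Product: 14 ethyl 2-[(2S,5R,6S,10S)-7,7-ethylenedioxy-10-hydroxy-10-methyl-1-oxo-6-[3-(triisopropylsilyloxy)propyl]spiro[4.5]decan-2-yl]acetate, via lithium enolate 12 (not isolated), via silyl ether 13 (not isolated)
Conditions: MeLi, THF, 0 °C; BrCH2CO2Et, DMPU, −78 to −30 °C; then AcOH–THF–H2O, rt
Reagents that add atoms: ethyl bromoacetate, BrCC(=O)OCC
Why: The lithium enolate is released regiospecifically from the silyl enol ether and alkylated (SN2); the electrophile should approach C-2 from the cyclopentene face remote from the fully substituted C-10 (CH3, OSiMe3), giving the C-2 arm trans to C-10, and any C-2 epimer cannot lactonise in step 7 and is removed there.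

Step 7
Reactants: 14
Product: 17 γ-lactone (C1–O to the acetic acid carbonyl) of [(1R,2S,5S,6S,10S)-1,10-dihydroxy-10-methyl-7-oxo-6-[3-(triisopropylsilyloxy)propyl]spiro[4.5]decan-2-yl]acetic acid, via hydroxy ester 15 (not isolated), via ketal lactone 16 (not isolated)
Conditions: Me4NBH(OAc)3, MeCN–AcOH, −20 °C; then TsOH·H2O (cat.), acetone–H2O, 40 °C
Reagents that add atoms: water, O
Why: Evans–Saksena reduction: the borohydride bound to the C-10 hydroxyl delivers hydride to the C-1 carbonyl face on the C-10 side, so the 1-OH should form cis to the C-2 arm; acid then closes the cis-fused γ-lactone and hydrolyses the dioxolane.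

Step 8
Reactants: 18 diethyl {2-[methoxy(methyl)amino]-2-oxoethyl}phosphonate
Product: 19 diethyl {1-[methoxy(methyl)amino]-1-oxopropan-2-yl}phosphonate (racemic)
Conditions: NaH (1.0 equiv), MeI (1.0 equiv), THF, 0 °C to rt
Reagents that add atoms: iodomethane, CI
Why: C-alkylation of the stabilised phosphonate carbanion; the stereocentre is racemic and disappears in step 9.

Step 9
Reactants: 17; 19
Product: 20 (E)-N-methoxy-N-methyl-2-[(1R,2S,5S,6R,10S)-lactone-7-ylidene]propanamide, that is 17 with C7=O replaced by C7=C(CH3)C(=O)N(OCH3)CH3, amide carbon trans to C-6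
Conditions: NaH, THF, 0 to 60 °C
Reagents that add atoms: none
Why: Horner–Wadsworth–Emmons olefination of the only ketone; reversible addition should place the bulkier amide group anti to the branched C-6 (E), the weakly basic phosphonate anion should not deprotonate the shielded H-6, and the lactone is inert.

Step 10
Reactants: 20
Product: 21 α-(hydroxymethylene) lactone of 20 (Z enol, hydroxyl cis to the lactone carbonyl)
Conditions: NaH, HCO2Et, EtOH (cat.), THF, 0 °C to rt; 1 M HCl
Reagents that add atoms: ethyl formate, CCOC=O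
Why: Claisen-type formylation at the only acidic C–H (lactone α-CH2); the amide and the tertiary alkoxide are inert to ethoxide and no stereocentre is formed.

Step 11
Reactants: 21
Product: 22 (Z)-enol triflate of 21 (triflate cis to the lactone carbonyl)
Conditions: PhNTf2, Et3N, LiOTf, CH2Cl2, 0 °C to rt
Reagents that add atoms: N-phenylbis(trifluoromethanesulfonimide), O=S(=O)(N(c1ccccc1)S(=O)(=O)C(F)(F)F)C(F)(F)F
Why: O-sulfonylation of the lithium-chelated enolate of a 1,3-dicarbonyl compound (enol triflate formation); chelation between the enolate oxygen and the lactone carbonyl should put the triflate cis to C=O, and the amine base leaves the tertiary alcohol untouched.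

Step 12
Reactants: 23 6-methylhept-5-en-2-one
Product: 24 6-methylhepta-1,5-dien-2-yl trifluoromethanesulfonate
Conditions: LiN(i-Pr)2, THF, −78 °C; PhNTf2, −78 to 0 °C; H2O
Reagents that add atoms: N-phenylbis(trifluoromethanesulfonimide), O=S(=O)(N(c1ccccc1)S(=O)(=O)C(F)(F)F)C(F)(F)F
Why: Kinetic deprotonation of the methyl ketone at CH3 followed by O-triflation of the enolate (enol triflate formation).

Step 13
Reactants: 24; 25 (E)-1,2-bis(tributylstannyl)ethene (twofold excess)
Product: 26 tributyl[(1E)-7-methyl-3-methylideneocta-1,6-dien-1-yl]stannane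
Conditions: Pd(PPh3)4 (5 mol %), LiCl, THF, 60 °C
Reagents that add atoms: none
Why: Stille coupling at one C–Sn bond with retention of the E geometry; the excess of 25 suppresses double coupling.

Step 14
Reactants: 22; 26
Product: 27 (2Z,4E)-trienyl lactone: 20 carrying at the lactone α-carbon the alkylidene =CH–CH=CH–C(=CH2)CH2CH2CH=C(CH3)2, dienyl group cis to the lactone carbonyl
Conditions: Pd2(dba)3 (2.5 mol %), AsPh3, LiCl, NMP, rt to 40 °C
Reagents that add atoms: none
Why: Stille coupling of an alkenyl triflate with an alkenylstannane is stereoretentive at both partners, so the Z alkylidene and the E disubstituted alkene of the triene are both transferred.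

Step 15
Reactants: 27
Product: 28 primary alcohol from 27 (3-hydroxypropyl chain free)
Conditions: HF·pyridine, pyridine, THF, 0 °C to rt
Reagents that add atoms: none
Why: Fluoride-mediated cleavage of the primary silyl ether, done before any acid-sensitive dienylic alcohol or enal is present.

Step 16
Reactants: 28
Product: 29 target, (E)-2-[(1R,2S,5S,6R,10S)-1,10-dihydroxy-6-(3-hydroxypropyl)-2-[(2Z,4E)-1-hydroxy-10-methyl-6-methylideneundeca-2,4,9-trien-2-yl]-10-methylspiro[4.5]decan-7-ylidene]propanal
Conditions: i-Bu2AlH (excess), CH2Cl2, −78 to 0 °C; aq. KNaC4H4O6 (potassium sodium tartrate)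
Reagents that add atoms: none
Why: Hydride reduction: the lactone is reduced 1,2 to the diol (freeing the C-1 hydroxyl and the allylic CH2OH), while the N-methoxy-N-methylamide is held as its aluminium chelate and gives the aldehyde only on work-up; no stereocentre or alkene geometry is touched.

**Compound list**

1 | (3-bromopropoxy)triisopropylsilane | BrCCCO[Si](C(C)C)(C(C)C)C(C)C | starting material
2 | 1,4-dioxaspiro[4.5]dec-6-en-8-one | O=C1C=CC2(CC1)OCCO2 | starting material
3 | cyclobutanone | O=C1CCC1 | starting material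
4 | [3-(triisopropylsilyloxy)propyl]magnesium bromide | Br[Mg]CCCO[Si](C(C)C)(C(C)C)C(C)C | intermediate
5 | bromomagnesium (6S)-6-[3-(triisopropylsilyloxy)propyl]-1,4-dioxaspiro[4.5]dec-7-en-8-olate | Br[Mg]OC1=C[C@H](CCCO[Si](C(C)C)(C(C)C)C(C)C)C2(OCCO2)CC1 | intermediate
6 | (6S,7R)-7-(1-hydroxycyclobutyl)-6-[3-(triisopropylsilyloxy)propyl]-1,4-dioxaspiro[4.5]decan-8-one | O=C1CCC2(OCCO2)[C@@H](CCCO[Si](C(C)C)(C(C)C)C(C)C)[C@@H]1C3(O)CCC3 | intermediate
7 | (6S)-7-cyclobutylidene-6-[3-(triisopropylsilyloxy)propyl]-1,4-dioxaspiro[4.5]decan-8-one | O=C1CCC2(OCCO2)[C@@H](CCCO[Si](C(C)C)(C(C)C)C(C)C)C1=C3CCC3 | intermediate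
8 | (6S,8S)-7-cyclobutylidene-8-methyl-6-[3-(triisopropylsilyloxy)propyl]-1,4-dioxaspiro[4.5]decan-8-ol | C[C@]1(O)CCC2(OCCO2)[C@@H](CCCO[Si](C(C)C)(C(C)C)C(C)C)C1=C3CCC3 | intermediate
9 | (6S,7R,8S)-7-cyclobutyl-7,1′-epoxy-8-methyl-6-[3-(triisopropylsilyloxy)propyl]-1,4-dioxaspiro[4.5]decan-8-ol (oxaspiro[2.3]hexane, oxirane oxygen cis to 8-OH) | C[C@]1(O)CCC2(OCCO2)[C@@H](CCCO[Si](C(C)C)(C(C)C)C(C)C)[C@@]13OC34CCC4 | intermediate
10 | (5R,6S,10S)-10-hydroxy-10-methyl-6-[3-(triisopropylsilyloxy)propyl]spiro[4.5]decane-1,7-dione 7-ethylene ketal | O=C1CCC[C@]12[C@H](CCCO[Si](C(C)C)(C(C)C)C(C)C)C3(OCCO3)CC[C@]2(C)O | intermediate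
11 | (5R,6S,10S)-10-methyl-6-[3-(triisopropylsilyloxy)propyl]-1,10-bis(trimethylsilyloxy)spiro[4.5]dec-1-en-7-one ethylene ketal | C[Si](C)(C)OC1=CCC[C@]12[C@H](CCCO[Si](C(C)C)(C(C)C)C(C)C)C3(OCCO3)CC[C@]2(C)O[Si](C)(C)C | intermediate
12 | lithium C1-enolate corresponding to 11 (10-OSiMe3 retained) | [Li]OC1=CCC[C@]12[C@H](CCCO[Si](C(C)C)(C(C)C)C(C)C)C3(OCCO3)CC[C@]2(C)O[Si](C)(C)C | intermediate
13 | ethyl 2-[(2S,5R,6S,10S)-7,7-ethylenedioxy-10-methyl-1-oxo-6-[3-(triisopropylsilyloxy)propyl]-10-(trimethylsilyloxy)spiro[4.5]decan-2-yl]acetate | CCOC(=O)C[C@@H]1CC[C@]2([C@H](CCCO[Si](C(C)C)(C(C)C)C(C)C)C3(OCCO3)CC[C@]2(C)O[Si](C)(C)C)C1=O | intermediate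
14 | ethyl 2-[(2S,5R,6S,10S)-7,7-ethylenedioxy-10-hydroxy-10-methyl-1-oxo-6-[3-(triisopropylsilyloxy)propyl]spiro[4.5]decan-2-yl]acetate | CCOC(=O)C[C@@H]1CC[C@]2([C@H](CCCO[Si](C(C)C)(C(C)C)C(C)C)C3(OCCO3)CC[C@]2(C)O)C1=O | intermediate
15 | ethyl 2-[(1R,2S,5S,6S,10S)-7,7-ethylenedioxy-1,10-dihydroxy-10-methyl-6-[3-(triisopropylsilyloxy)propyl]spiro[4.5]decan-2-yl]acetate | CCOC(=O)C[C@@H]1CC[C@]2([C@H](CCCO[Si](C(C)C)(C(C)C)C(C)C)C3(OCCO3)CC[C@]2(C)O)[C@@H]1O | intermediate
16 | cis-fused γ-lactone of the acid of 15 (1R,2S,5S,6S,10S; ketal retained) | O=C1C[C@@H]2CC[C@]3([C@H](CCCO[Si](C(C)C)(C(C)C)C(C)C)C4(OCCO4)CC[C@]3(C)O)[C@@H]2O1 | intermediate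
17 | cis-fused γ-lactone with free C-7 ketone (1R,2S,5S,6S,10S) | O=C1C[C@@H]2CC[C@]3([C@H](CCCO[Si](C(C)C)(C(C)C)C(C)C)C(=O)CC[C@]3(C)O)[C@@H]2O1 | intermediate
18 | diethyl {2-[methoxy(methyl)amino]-2-oxoethyl}phosphonate | CCOP(=O)(OCC)CC(=O)N(C)OC | starting material
19 | diethyl {1-[methoxy(methyl)amino]-1-oxopropan-2-yl}phosphonate (racemic) | CCOP(=O)(OCC)C(C)C(=O)N(C)OC | intermediate
20 | (E)-N-methoxy-N-methyl enamide lactone (1R,2S,5S,6R,10S) | O=C1C[C@@H]2CC[C@]3([C@H](CCCO[Si](C(C)C)(C(C)C)C(C)C)/C(=C(\C)C(=O)N(C)OC)CC[C@]3(C)O)[C@@H]2O1 | intermediate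
21 | α-(hydroxymethylene) lactone of 20 (Z enol) | O=C1/C(=C\O)[C@@H]2CC[C@]3([C@H](CCCO[Si](C(C)C)(C(C)C)C(C)C)/C(=C(\C)C(=O)N(C)OC)CC[C@]3(C)O)[C@@H]2O1 | intermediate
22 | (Z)-enol triflate of 21 | O=C1/C(=C\OS(=O)(=O)C(F)(F)F)[C@@H]2CC[C@]3([C@H](CCCO[Si](C(C)C)(C(C)C)C(C)C)/C(=C(\C)C(=O)N(C)OC)CC[C@]3(C)O)[C@@H]2O1 | intermediate
23 | 6-methylhept-5-en-2-one | CC(=O)CCC=C(C)C | starting material
24 | 6-methylhepta-1,5-dien-2-yl trifluoromethanesulfonate | C=C(OS(=O)(=O)C(F)(F)F)CCC=C(C)C | intermediate
25 | (E)-1,2-bis(tributylstannyl)ethene | CCCC[Sn](CCCC)(CCCC)/C=C/[Sn](CCCC)(CCCC)CCCC | starting material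
26 | tributyl[(1E)-7-methyl-3-methylideneocta-1,6-dien-1-yl]stannane | C=C(/C=C/[Sn](CCCC)(CCCC)CCCC)CCC=C(C)C | intermediate
27 | (2Z,4E)-trienyl lactone enamide, silyl ether | O=C1/C(=C\C=C\C(=C)CCC=C(C)C)[C@@H]2CC[C@]3([C@H](CCCO[Si](C(C)C)(C(C)C)C(C)C)/C(=C(\C)C(=O)N(C)OC)CC[C@]3(C)O)[C@@H]2O1 | intermediate
28 | (2Z,4E)-trienyl lactone enamide, free primary alcohol | O=C1/C(=C\C=C\C(=C)CCC=C(C)C)[C@@H]2CC[C@]3([C@H](CCCO)/C(=C(\C)C(=O)N(C)OC)CC[C@]3(C)O)[C@@H]2O1 | intermediate
29 | CNP0246965.2, (E)-2-[(1R,2S,5S,6R,10S)-1,10-dihydroxy-6-(3-hydroxypropyl)-2-[(2Z,4E)-1-hydroxy-10-methyl-6-methylideneundeca-2,4,9-trien-2-yl]-10-methylspiro[4.5]decan-7-ylidene]propanal | C=C(/C=C/C=C(\CO)[C@@H]1CC[C@]2([C@H](CCCO)/C(=C(\C)C=O)CC[C@]2(C)O)[C@@H]1O)CCC=C(C)C | target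

**Summary**

Total step count: 16. Longest linear sequence: 13 steps (steps 1–7, 9–11, 14–16); steps 8 and 12–13 are convergent branches.

**Steps most likely to fail**

Step 4. Oxygen may be transferred to the wrong alkene face, or the 1,2-shift may lose stereochemical fidelity through a long-lived cation or a competing shift from the carbinol carbon. The fallback sets out from 8 and returns at 10. Compound 8 is epoxidised without hydroxyl direction by dimethyldioxirane in acetone–methanol, where attack should come from the open face anti to the hydroxyl and the chain. This should give the epimeric spiro-epoxide (6S,7S,8S)-7-cyclobutyl-7,1′-epoxy-8-methyl-6-[3-(triisopropylsilyloxy)propyl]-1,4-dioxaspiro[4.5]decan-8-ol F1. LiI in THF then opens the oxirane at C-7 with inversion to an iodo alkoxide, and the cyclobutane bond displaces iodide in a second invertive 1,2-shift. Net retention at C-7 should converge on 10 without a free carbocation.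

Step 9. Addition of the phosphonate anion to the hindered C-7 ketone may be slow, leaving room for enolisation with epimerisation at C-6, or the E/Z control may be poor. The fallback sets out from 17 and returns at 20. Isopropenylmagnesium bromide with CeCl3 (THF, −78 °C) adds to the ketone in preference to the lactone and should give the tertiary allylic alcohol, the 7-hydroxy-7-(prop-1-en-2-yl) lactone F2 (either C-7 epimer serves). Pyridinium chlorochromate (C5H5NH)[CrO3Cl] in CH2Cl2 then effects the Dauben–Babler oxidative 1,3-transposition, whose cyclic chromate shift should place the oxygenated carbon on the less hindered C-8 side, giving the (E)-2-(lactone-7-ylidene)propanal F3. Pinnick oxidation (NaClO2, NaH2PO4, 2-methylbut-2-ene) gives the (E)-2-(lactone-7-ylidene)propanoic acid F4. Carbodiimide coupling with N,O-dimethylhydroxylamine returns 20.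

Step 11. The triflate may form with the wrong enol geometry (trans to the lactone carbonyl), which would carry the dienyl group to the wrong side in step 14. The fallback sets out from 20 and returns at 27. The lactone enolate of 20 (LiN(SiMe3)2, THF, −78 °C) is phosphinylated at carbon with bis(2-methylphenyl) phosphorochloridite and oxidised with t-BuOOH to the α-[bis(2-methylphenoxy)phosphoryl] lactone F5. Triflate 24 is converted by a Heck reaction with acrolein (Pd(OAc)2, NaHCO3, n-Bu4NCl, DMF) into (2E)-8-methyl-4-methylidenenona-2,7-dienal F6. A Z-selective diaryl phosphonate Horner–Wadsworth–Emmons olefination of F6 with F5 (NaH, THF, −78 °C) should then give 27 directly, with the dienyl group cis to the lactone carbonyl.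

Further compounds
F1 | step 4 | (6S,7S,8S)-7-cyclobutyl-7,1′-epoxy-8-methyl-6-[3-(triisopropylsilyloxy)propyl]-1,4-dioxaspiro[4.5]decan-8-ol (oxirane oxygen trans to 8-OH) | C[C@]1(O)CCC2(OCCO2)[C@@H](CCCO[Si](C(C)C)(C(C)C)C(C)C)[C@]13OC34CCC4
F2 | step 9 | 7-hydroxy-7-(prop-1-en-2-yl) lactone from 17 (C-7 epimers) | O=C1C[C@@H]2CC[C@]3([C@H](CCCO[Si](C(C)C)(C(C)C)C(C)C)C(O)(C(C)=C)CC[C@]3(C)O)[C@@H]2O1
F3 | step 9 | (E)-2-(lactone-7-ylidene)propanal | O=C1C[C@@H]2CC[C@]3([C@H](CCCO[Si](C(C)C)(C(C)C)C(C)C)/C(=C(\C)C=O)CC[C@]3(C)O)[C@@H]2O1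
F4 | step 9 | (E)-2-(lactone-7-ylidene)propanoic acid | O=C1C[C@@H]2CC[C@]3([C@H](CCCO[Si](C(C)C)(C(C)C)C(C)C)/C(=C(\C)C(=O)O)CC[C@]3(C)O)[C@@H]2O1
F5 | step 11 | α-[bis(2-methylphenoxy)phosphoryl] lactone from 20 (α-carbon epimers) | O=C1C(P(=O)(Oc4ccccc4C)Oc4ccccc4C)[C@@H]2CC[C@]3([C@H](CCCO[Si](C(C)C)(C(C)C)C(C)C)/C(=C(\C)C(=O)N(C)OC)CC[C@]3(C)O)[C@@H]2O1
F6 | step 11 | (2E)-8-methyl-4-methylidenenona-2,7-dienal | C=C(/C=C/C=O)CCC=C(C)C
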